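## The problem

The target is a (1(10)Z,4E)-germacradien-12,8-olide carrying (Z)-2-methylbut-2-enoate (angelate) esters on O6 and O11. Numbering used throughout: ring C1–C10; C11 (bearing the C13 methyl) and the lactone carbonyl C12 on C7; C14 on C10; C15 on C4.

- **Ring.** A ten-membered carbocycle with a Z and an E trisubstituted alkene in a 1,5-relationship has to be closed, trans-fused at C7–C8 to a γ-lactone. End-to-end closure of such a ring is entropically poor, and the finished ring is open to acid-induced transannular cyclisation and to thermal Cope rearrangement.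
- **Stereocentres.** C6, C7, C8 and C11 are contiguous. C8 can be set first by a reagent and can then steer C7. The C6/C7 relation can be taken from an alkene geometry. The quaternary C11 is best set last, on the rigid lactone, by the C6 branch on the neighbouring C7.
- **Oxygen atoms.** O6, O8 and O11 have to be told apart.
- **Fragile groups.** Angelates isomerise to tiglates under nucleophilic catalysis, acid or heat, and one of them sits on a tertiary α-carbonyl alcohol, so both are introduced at the very end.
- **Enabling feature.** The array C6(OH)–C7(H)–C11–C12 is a homoallylic alcohol once C11–C12 is written as a vinyl group, and the carbinol is also allylic to C4=C5. This is the retron of a [2,3]-Wittig shift of a C6–O–C12 allyl ether. Tying C6 to C12 through oxygen replaces the ten-membered ring by a 13-membered ether that is much easier to close.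

## Retrosynthesis

**Ester bonds.** The two angelate C–O bonds are cut first, 33 ⇒ diol 31 + angelic anhydride 32. Any earlier introduction would expose a Z enoate to enolate chemistry. The forward step has to acylate a secondary and a tertiary alkoxide without Z→E isomerisation.

**C11.** The C11–CH3 and C11–O bonds are cut next, 31 ⇒ 30 ⇒ 29 ⇒ 28 ⇒ lactone 27. Oxygen goes on first and methyl last, because the last group enters the lactone enolate trans to the C6 branch on C7, and in the target it is the methyl group that is trans to C6. The reverse order would be expected to give the C11 epimer. Lactone 27 has neither C13 nor a C11 stereocentre.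

**Lactone.** The O8–C12 bond is cut and C12 is taken back to a primary alcohol and then to an alkene terminus: 27 ⇒ diol 25 ⇒ 24 ⇒ triene 22 ⇒ alcohol 21. The monosubstituted vinyl group is the only alkene that 9-BBN attacks. O8 arrives silylated (tert-butyldimethylsilyl) from the acyclic stage, and O6 is capped with the more robust triisopropylsilyl group so that O8 can be freed alone.

**Ring (key cut).** C6–C7 is cut and O–C12 is reconnected, 21 ⇒ 13-membered diallylic ether 20. Cutting any ring bond in the ordinary sense would demand an end-to-end ten-membered ring closure. This cut instead makes the carbocycle by contraction of a larger ring and sets C6 and C7 in the same event. The forward step needs lithiation at C6 and not at C12, and a relay of configuration from C8 to C7. Because C12 belongs to the less substituted allyl unit, it is deuterated (CD2) so that a kinetic isotope effect works against the unwanted deprotonation. The label is lost when C12 becomes the lactone carbonyl.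

**Ether.** The C6–O bond is cut, 20 ⇒ chloro alcohol 19 ⇒ 18 ⇒ alcohol 17. The opposite polarity (leaving group on C12) would need an extra protecting-group exchange. The C6 alcohol is free in 17 and becomes the chloride, and the C12 hydroxyl is released afterwards from its primary silyl ether.

**C2–C3.** This is the only bond flanked by two allyl units, so 17 ⇒ allylic sulfone 11 + allylic bromide 15 (through 16). Both alkene geometries are bought with the fragments. The forward reaction needs α-alkylation of the sulfonyl carbanion and reductive removal of sulfur without moving the C1=C10 alkene.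

**Sulfone fragment.** 11 ⇒ diol 10 ⇒ ester 9 ⇒ 8 ⇒ aldehyde 5 + ylide 6 (C7=C11 by Wittig olefination, O8 by proline-catalysed α-aminoxylation); 5 ⇒ sulfone 3 ⇒ nerol 1 by cleavage of the terminal alkene. Nerol supplies C1, C2, C7–C10 and C14 with the Z alkene in place.

**Bromide fragment.** 15 ⇒ 14 ⇒ prenyl acetate 12 by allylic oxidation of the E methyl group. It supplies C3–C6 and C15 with the E alkene.

## Roads not taken

**Alternative 1:** The cut is C7–C11. In the forward direction the lithium enolate (LiN(SiMe3)2) of the O-silyl lactate ester A1 opens the neighbouring cis-epoxide at C7 (5-exo) and gives lactone A2.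
- Merits: one step makes the lactone, the quaternary C11 with its oxygen and methyl group (both from lactic acid), C7 by inversion and the free C6 hydroxyl. O6 (free) and O11 (silylated) are distinguished without extra steps. This is better than the chosen plan, which spends steps 19–21 on C11 and steps 15 and 17 on oxygen differentiation.
- Weak points: A2 is still acyclic between C2 and C5, and C3, C4 and C15 are missing. The ten-membered ring with its E trisubstituted alkene would have to be closed later, end to end, on a base-sensitive lactone. The C11 configuration depends on enolate geometry and face. An ester enolate whose alkoxy part is a secondary alkoxide can also fragment to a ketene.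
- Comparison: the chosen plan sets against this an early ring closure with direct precedent, and both ring alkenes taken from commercial terpenes.

**Alternative 2:** The cut is C3–C4. 9-BBN is added to the terminal alkene of diene A3 and the alkylborane is coupled with the C4 alkenyl iodide (PdCl2(dppf), aqueous base) to give the bis-silylated lactone A4.
- Merits: all four stereocentres and the lactone are built on open-chain or five-ring substrates. The E geometry at C4=C5 is carried over from the iodide with certainty. The sensitive cyclodecadiene exists only for the last few steps. In these respects it is better than the chosen plan, which carries the ring through nine steps.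
- Weak points: the ten-membered ring has to form by reductive elimination from an eleven-membered palladacycle, in competition with β-hydride elimination and dimerisation. Hydroboration of a conjugated diene is less clean than that of an isolated vinyl group. Aqueous base endangers the lactone. The riskiest step comes at the end of the longest sequence.
- Comparison: the chosen plan closes its ring at step 14 on simple material and creates two stereocentres while doing so.

**Alternative 3:** The cut is C8–C9. The aldehyde of A5 is attacked by C9 of the tethered α-substituted allyl pinacolboronate through a chair, giving cyclodecadienol A6.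
- Merits: ring closure, the C8 carbinol and the Z C1=C10 alkene arise together under neutral conditions. A6 has O8 free next to the C12 ester and O6 silylated, so lactonisation needs no protecting-group steps. Here it is better than the chosen plan by about two steps.
- Weak points: intramolecular allylboration is established for five- to seven-membered rings, not for a ten-membered ring that must accommodate a bicyclic chair. Z selectivity depends on the boron-bearing stereocentre C1, which has to be made in defined form. Aldehyde A5 has an epimerisable C7 and a β-silyloxy group. C11 still needs the same three steps.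
- Comparison: the chosen plan is preferred because its ring-forming step has precedent for exactly this ring size.

Key step: step 14

Remarks:
- CIP descriptors in the names refer to the compound named; priorities at C7 change with the oxygen substituents although the spatial arrangement does not.
- Compounds 10, 11 and 16–26 carry two deuterium atoms on C12.
- Assumption: angelic anhydride 32 is used as a purchased reagent; it is one dehydration step from angelic acid.

**Step 1**
Reactants: 1 nerol
Product: 3 neryl phenyl sulfone, via neryl bromide 2 (not isolated)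
Conditions: PBr3, Et2O, −10 °C; then PhSO2Na, DMF, rt
Reagents that add atoms: phosphorus tribromide BrP(Br)Br; sodium benzenesulfinate [Na+].[O-]S(=O)c1ccccc1
Why: Bromination of the primary allylic alcohol at low temperature and SN2 S-alkylation of the sulfinate should give the allylic sulfone with the Z alkene and its position unchanged.

**Step 2**
Reactants: 3 neryl phenyl sulfone
Product: 5 (4Z)-4-methyl-6-(phenylsulfonyl)hex-4-enal, via epoxide 4 (not isolated)
Conditions: mCPBA, CH2Cl2, 0 °C; then H5IO6, THF/H2O, 0 °C → rt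
Reagents that add atoms: 3-chloroperbenzoic acid OOC(=O)c1cccc(Cl)c1; water O
Why: Prilezhaev epoxidation should take the remote alkene because the other one is deactivated by the allylic sulfonyl group; periodic acid hydrolyses the epoxide and cleaves the glycol to the aldehyde and acetone.

**Step 3**
Reactants: 5 (4Z)-4-methyl-6-(phenylsulfonyl)hex-4-enal; 6 ethyl (triphenylphosphoranylidene)acetate
Product: 8 ethyl (2E,4R,6Z)-4-(anilinooxy)-6-methyl-8-(phenylsulfonyl)octa-2,6-dienoate, via α-anilinooxy aldehyde 7 (not isolated)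
Conditions: PhNO, L-proline (20 mol %), DMSO, rt; then 6, 0 °C → rt
Reagents that add atoms: nitrosobenzene O=Nc1ccccc1
Why: Proline-catalysed α-aminoxylation (enamine attack on the nitroso oxygen in a hydrogen-bonded transition state) sets C8, and L-proline is known to give the R α-oxy aldehyde from unbranched aldehydes; the labile aldehyde is trapped at once by the stabilised Wittig ylide, which should give the E enoate.

**Step 4**
Reactants: 8 ethyl (2E,4R,6Z)-4-(anilinooxy)-6-methyl-8-(phenylsulfonyl)octa-2,6-dienoate
Product: 9 ethyl (2E,4R,6Z)-4-hydroxy-6-methyl-8-(phenylsulfonyl)octa-2,6-dienoate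
Conditions: Zn, AcOH/EtOH, 0 °C → rt
Reagents that add atoms: none
Why: Zn in acetic acid reduces the weak N–O bond to the alcohol and aniline; the enoate, the sulfone and the alkenes are not reduced under these conditions.

**Step 5**
Reactants: 9 ethyl (2E,4R,6Z)-4-hydroxy-6-methyl-8-(phenylsulfonyl)octa-2,6-dienoate
Product: 10 (2E,4R,6Z)-6-methyl-8-(phenylsulfonyl)(1,1-2H2)octa-2,6-diene-1,4-diol
Conditions: LiAlD4, AlCl3 (3:1), Et2O, 0 °C; then 9, −20 → 0 °C; aqueous potassium sodium tartrate
Reagents that add atoms: lithium aluminium deuteride [Li+].[2H][Al-]([2H])([2H])[2H]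
Why: AlD3 reduces α,β-unsaturated esters in the 1,2 sense only, so the E allylic alcohol should form with both C12 hydrogens replaced by deuterium; the sulfone is inert to this non-basic hydride.

**Step 6**
Reactants: 10 (2E,4R,6Z)-6-methyl-8-(phenylsulfonyl)(1,1-2H2)octa-2,6-diene-1,4-diol
Product: 11 (2E,4R,6Z)-1,4-bis(tert-butyldimethylsilyloxy)-6-methyl-8-(phenylsulfonyl)(1,1-2H2)octa-2,6-diene
Conditions: TBSCl, imidazole, DMF, rt
Reagents that add atoms: tert-butyldimethylsilyl chloride CC(C)(C)[Si](C)(C)Cl
Why: Standard silylation of both hydroxyls; the primary and the secondary silyl ether can be told apart later by their rate of cleavage (step 12).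

**Step 7**
Reactants: 12 prenyl acetate
Product: 14 (2E)-4-hydroxy-3-methylbut-2-en-1-yl acetate, via enal 13 (not isolated)
Conditions: SeO2 (cat.), t-BuOOH, CH2Cl2, rt; then NaBH4, MeOH, 0 °C
Reagents that add atoms: selenium dioxide O=[Se]=O (oxygen donor, reoxidised by tert-butyl hydroperoxide CC(C)(C)OO)
Why: Allylic oxidation with SeO2 (ene reaction, then [2,3]-shift) attacks the E methyl group of a trisubstituted alkene; NaBH4 returns over-oxidised enal 13 to the alcohol without touching the acetate at 0 °C.

**Step 8**
Reactants: 14 (2E)-4-hydroxy-3-methylbut-2-en-1-yl acetate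
Product: 15 (2E)-4-bromo-3-methylbut-2-en-1-yl acetate
Conditions: CBr4, PPh3, CH2Cl2, 0 °C
Reagents that add atoms: carbon tetrabromide BrC(Br)(Br)Br
Why: Appel bromination of a primary allylic alcohol goes by SN2 displacement of the alkoxyphosphonium ion and should leave the alkene geometry and position untouched.

**Step 9**
Reactants: 11 (2E,4R,6Z)-1,4-bis(tert-butyldimethylsilyloxy)-6-methyl-8-(phenylsulfonyl)(1,1-2H2)octa-2,6-diene; 15 (2E)-4-bromo-3-methylbut-2-en-1-yl acetate
Product: 16 (2E,6Z,9R,10E)-9,12-bis(tert-butyldimethylsilyloxy)-3,7-dimethyl-5-(phenylsulfonyl)(12,12-2H2)dodeca-2,6,10-trien-1-yl acetate (both C5 epimers)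
Conditions: n-BuLi, THF, −78 °C; then 15, −78 → −40 °C
Reagents that add atoms: none
Why: Alkylation of a lithiated allylic sulfone takes place at the α-carbon, and the primary allylic bromide reacts far faster than the acetate; this forms C2–C3, and the sulfone-bearing centre is removed in step 10, so its configuration does not matter.

**Step 10**
Reactants: 16 (2E,6Z,9R,10E)-9,12-bis(tert-butyldimethylsilyloxy)-3,7-dimethyl-5-(phenylsulfonyl)(12,12-2H2)dodeca-2,6,10-trien-1-yl acetate
Product: 17 (2E,6Z,9R,10E)-9,12-bis(tert-butyldimethylsilyloxy)-3,7-dimethyl(12,12-2H2)dodeca-2,6,10-trien-1-ol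
Conditions: LiBHEt3 (5 equiv), THF, 0 °C; then Pd(dppp)Cl2 (5 mol %), 0 °C → rt
Reagents that add atoms: none
Why: The hydride first cleaves the acetate, so that O6 is an alkoxide that zerovalent palladium cannot ionise; palladium-catalysed hydride substitution of the allylic sulfone then delivers hydride to the less substituted terminus (C2) of the π-allyl intermediate, which should keep C1=C10 in place and Z, and at 0 °C the allylic silyl ethers are much poorer leaving groups than the sulfinate.

**Step 11**
Reactants: 17 (2E,6Z,9R,10E)-9,12-bis(tert-butyldimethylsilyloxy)-3,7-dimethyl(12,12-2H2)dodeca-2,6,10-trien-1-ol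
Product: 18 (2E,6Z,9R,10E)-9,12-bis(tert-butyldimethylsilyloxy)-1-chloro-3,7-dimethyl(12,12-2H2)dodeca-2,6,10-triene
Conditions: NCS, Me2S, CH2Cl2, −20 → 0 °C
Reagents that add atoms: N-chlorosuccinimide O=C1CCC(=O)N1Cl
Why: Corey–Kim chlorination turns primary allylic alcohols into the chlorides without allylic transposition and under conditions that silyl ethers tolerate.

**Step 12**
Reactants: 18 (2E,6Z,9R,10E)-9,12-bis(tert-butyldimethylsilyloxy)-1-chloro-3,7-dimethyl(12,12-2H2)dodeca-2,6,10-triene
Product: 19 (2E,4R,6Z,10E)-4-(tert-butyldimethylsilyloxy)-12-chloro-6,10-dimethyl(1,1-2H2)dodeca-2,6,10-trien-1-ol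
Conditions: HF·pyridine, pyridine, THF, 0 °C
Reagents that add atoms: none
Why: Buffered HF·pyridine cleaves an unhindered primary silyl ether well before a secondary one, and the aprotic medium should spare the allylic chloride.

**Step 13**
Reactants: 19 (2E,4R,6Z,10E)-4-(tert-butyldimethylsilyloxy)-12-chloro-6,10-dimethyl(1,1-2H2)dodeca-2,6,10-trien-1-ol
Product: 20 (3E,7Z,10R,11E)-10-(tert-butyldimethylsilyloxy)-4,8-dimethyl(13,13-2H2)-1-oxacyclotrideca-3,7,11-triene
Conditions: NaH, THF, 45 °C, slow addition of 19 (final 2 mM)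
Reagents that add atoms: none
Why: Intramolecular Williamson etherification at high dilution, the known entry to 13-membered diallylic ethers: the primary allylic alkoxide displaces the primary allylic chloride by SN2, and the E C7=C11 alkene keeps the C12 alkoxide away from the C8 silyl group so that no silyl transfer can occur.

**Step 14**
Reactants: 20 (3E,7Z,10R,11E)-10-(tert-butyldimethylsilyloxy)-4,8-dimethyl(13,13-2H2)-1-oxacyclotrideca-3,7,11-triene
Product: 21 (1S,2E,6Z,9R,10R)-9-(tert-butyldimethylsilyloxy)-10-[(2,2-2H2)ethenyl]-3,7-dimethylcyclodeca-2,6-dien-1-ol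
Conditions: n-BuLi (1.5 equiv), THF, −78 °C; AcOH, −78 °C
Reagents that add atoms: none
Why: n-BuLi removes a C6 proton (α to oxygen, allylic to C4=C5), and the α-oxy allyllithium adds through C6 to C7 of the E C7=C11 alkene across the ring in a five-membered envelope transition state while the π bond moves to C11=C12 and O–C12 breaks, leaving the C6 lithium alkoxide. The closest known reaction type is the [2,3]-Wittig ring contraction of 13-membered diallylic and allyl propargyl ethers to cyclodecenols. The ten-membered carbocycle is closed by transannular C6–C7 bond formation that contracts the ether ring by three atoms; both termini are already held in one ring, and the strain of the Z,E-cyclodecadiene is paid for by the change from carbanion to alkoxide. The anti relation of C6 and C7 follows from the E geometry of C7=C11 with the C5 substituent in the less crowded exo position of the envelope. The sense at C7 is set by C8: with H8 near the alkene plane (least allylic strain) the new bond forms anti to the C8–O bond, which gives 10R in 21. The step needs lithiation at C6 and not at C12, although C12 belongs to the less substituted allyl unit and its anion could expel the C8 silanolate by 1,4-elimination; the CD2 group slows that deprotonation by a primary kinetic isotope effect, and a C12 anion could in any case shift only onto the fully substituted C4. Low temperature favours the concerted [2,3] shift over the [1,2] shift, and protonation at −78 °C prevents silyl migration from O8 to the new alkoxide.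

**Step 15**
Reactants: 21 (1S,2E,6Z,9R,10R)-9-(tert-butyldimethylsilyloxy)-10-[(2,2-2H2)ethenyl]-3,7-dimethylcyclodeca-2,6-dien-1-ol
Product: 22 (6S,7S,8R)-8-(tert-butyldimethylsilyloxy)-6-(triisopropylsilyloxy)(12,12-2H2)-13-norgermacra-1(10)Z,4E,11-triene
Conditions: TIPSOTf, 2,6-lutidine, CH2Cl2, −40 → 0 °C
Reagents that add atoms: triisopropylsilyl trifluoromethanesulfonate CC(C)[Si](C(C)C)(C(C)C)OS(=O)(=O)C(F)(F)F
Why: The silyl triflate with a hindered base silylates hindered secondary alcohols without forming an alkoxide (no silyl migration) and without free acid that could trigger transannular cyclisation.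

**Step 16**
Reactants: 22 (6S,7S,8R)-8-(tert-butyldimethylsilyloxy)-6-(triisopropylsilyloxy)(12,12-2H2)-13-norgermacra-1(10)Z,4E,11-triene
Product: 24 (6S,7S,8R)-8-(tert-butyldimethylsilyloxy)-6-(triisopropylsilyloxy)(12,12-2H2)-13-norgermacra-1(10)Z,4E-dien-12-ol, via B-alkyl-9-BBN adduct 23 (not isolated)
Conditions: 9-BBN, THF, 0 °C → rt; then NaOH, H2O2, 0 °C
Reagents that add atoms: 9-borabicyclo[3.3.1]nonane B1C2CCCC1CCC2; hydrogen peroxide OO
Why: 9-BBN adds only to the monosubstituted vinyl group (boron on C12) and leaves both trisubstituted ring alkenes alone; oxidation of the C–B bond gives the primary alcohol.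

**Step 17**
Reactants: 24 (6S,7S,8R)-8-(tert-butyldimethylsilyloxy)-6-(triisopropylsilyloxy)(12,12-2H2)-13-norgermacra-1(10)Z,4E-dien-12-ol
Product: 25 (6S,7S,8R)-6-(triisopropylsilyloxy)(12,12-2H2)-13-norgermacra-1(10)Z,4E-diene-8,12-diol
Conditions: HF·pyridine, pyridine, THF, 0 °C → rt
Reagents that add atoms: none
Why: A secondary tert-butyldimethylsilyl ether is cleaved by buffered HF·pyridine well before a secondary triisopropylsilyl ether, and the buffer protects the acid-sensitive diene.

**Step 18**
Reactants: 25 (6S,7S,8R)-6-(triisopropylsilyloxy)(12,12-2H2)-13-norgermacra-1(10)Z,4E-diene-8,12-diol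
Product: 27 (6S,7S,8R)-6-(triisopropylsilyloxy)-13-norgermacra-1(10)Z,4E-dien-12,8-olide, via lactol 26 (not isolated)
Conditions: TEMPO (20 mol %), PhI(OAc)2, CH2Cl2, rt
Reagents that add atoms: none
Why: The oxoammonium ion from TEMPO oxidises the primary alcohol selectively, the aldehyde closes onto O8 and lactol 26 is oxidised on to the γ-lactone, whose trans fusion is fixed by C7 and C8; both deuterium atoms leave C12 and end as exchangeable O–D.

**Step 19**
Reactants: 27 (6S,7S,8R)-6-(triisopropylsilyloxy)-13-norgermacra-1(10)Z,4E-dien-12,8-olide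
Product: 28 (6S,7S,8R,11S)-11-hydroxy-6-(triisopropylsilyloxy)-13-norgermacra-1(10)Z,4E-dien-12,8-olide
Conditions: KN(SiMe3)2, THF, −78 °C; 2-(phenylsulfonyl)-3-phenyloxaziridine, −78 °C
Reagents that add atoms: 2-(phenylsulfonyl)-3-phenyloxaziridine O=S(=O)(c1ccccc1)N1OC1c1ccccc1
Why: Hydroxylation of the lactone enolate by an N-sulfonyloxaziridine; the expected major epimer (oxygen trans to the C6 branch) is shown, but the C11 configuration is of no consequence because the centre is enolised again in step 21.

**Step 20**
Reactants: 28 (6S,7S,8R,11S)-11-hydroxy-6-(triisopropylsilyloxy)-13-norgermacra-1(10)Z,4E-dien-12,8-olide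
Product: 29 (6S,7S,8R,11S)-11-(triethylsilyloxy)-6-(triisopropylsilyloxy)-13-norgermacra-1(10)Z,4E-dien-12,8-olide
Conditions: TESCl, imidazole, DMF, 0 °C → rt
Reagents that add atoms: chlorotriethylsilane CC[Si](Cl)(CC)CC
Why: Silylation of the secondary α-hydroxyl removes the acidic proton before the second enolisation.

**Step 21**
Reactants: 29 (6S,7S,8R,11S)-11-(triethylsilyloxy)-6-(triisopropylsilyloxy)-13-norgermacra-1(10)Z,4E-dien-12,8-olide
Product: 30 (6S,7S,8R,11R)-11-(triethylsilyloxy)-6-(triisopropylsilyloxy)germacra-1(10)Z,4E-dien-12,8-olide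
Conditions: LiN(i-Pr)2, THF, −78 °C; MeI, DMPU, −78 → −40 °C
Reagents that add atoms: iodomethane CI
Why: Alkylation of the α-silyloxy lactone enolate: methyl iodide should approach the planar C11 from the face opposite the C6 branch on the adjacent C7 (the usual trans alkylation of β-substituted γ-lactone enolates), which puts CH3 cis to H7 and the oxygen cis to C6 as in the target.

**Step 22**
Reactants: 30 (6S,7S,8R,11R)-11-(triethylsilyloxy)-6-(triisopropylsilyloxy)germacra-1(10)Z,4E-dien-12,8-olide
Product: 31 (6S,7R,8R,11R)-6,11-dihydroxygermacra-1(10)Z,4E-dien-12,8-olide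
Conditions: n-Bu4NF, AcOH (1:1), THF, 0 °C → rt
Reagents that add atoms: none
Why: Buffered fluoride removes both silyl ethers without strong acid (diene) or free alkoxide (lactone).

**Step 23**
Reactants: 31 (6S,7R,8R,11R)-6,11-dihydroxygermacra-1(10)Z,4E-dien-12,8-olide; 32 angelic anhydride
Product: 33 (6S,7S,8R,11R)-6,11-bis[(2Z)-2-methylbut-2-enoyloxy]germacra-1(10)Z,4E-dien-12,8-olide
Conditions: LiN(SiMe3)2 (2.2 equiv), THF, −78 °C; 32 (3 equiv), −78 → 0 °C
Reagents that add atoms: none
Why: Acylation of lithium alkoxides with angelic anhydride is a known way to angelates without Z→E isomerisation, since no nucleophilic catalyst is present that could add to the enoate; the alkoxide route is what the hindered tertiary C11 hydroxyl needs, and C11 has no α-hydrogen left, so the lactone cannot enolise.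

## Compound list

1 | nerol, (2Z)-3,7-dimethylocta-2,6-dien-1-ol | CC(C)=CCC/C(C)=C\CO | starting material
2 | neryl bromide, (2Z)-1-bromo-3,7-dimethylocta-2,6-diene | CC(C)=CCC/C(C)=C\CBr | intermediate
3 | neryl phenyl sulfone, {[(2Z)-3,7-dimethylocta-2,6-dien-1-yl]sulfonyl}benzene | CC(C)=CCC/C(C)=C\CS(=O)(=O)c1ccccc1 | intermediate
4 | 2,2-dimethyl-3-[(3Z)-3-methyl-5-(phenylsulfonyl)pent-3-en-1-yl]oxirane (racemic) | CC1(C)OC1CC/C(C)=C\CS(=O)(=O)c1ccccc1 | intermediate
5 | (4Z)-4-methyl-6-(phenylsulfonyl)hex-4-enal | O=CCC/C(C)=C\CS(=O)(=O)c1ccccc1 | intermediate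
6 | ethyl (triphenylphosphoranylidene)acetate | CCOC(=O)C=P(c1ccccc1)(c1ccccc1)c1ccccc1 | starting material
7 | (2R,4Z)-2-(anilinooxy)-4-methyl-6-(phenylsulfonyl)hex-4-enal | O=C[C@H](ONc1ccccc1)C/C(C)=C\CS(=O)(=O)c1ccccc1 | intermediate
8 | ethyl (2E,4R,6Z)-4-(anilinooxy)-6-methyl-8-(phenylsulfonyl)octa-2,6-dienoate | CCOC(=O)/C=C/[C@H](ONc1ccccc1)C/C(C)=C\CS(=O)(=O)c1ccccc1 | intermediate
9 | ethyl (2E,4R,6Z)-4-hydroxy-6-methyl-8-(phenylsulfonyl)octa-2,6-dienoate | CCOC(=O)/C=C/[C@H](O)C/C(C)=C\CS(=O)(=O)c1ccccc1 | intermediate
10 | (2E,4R,6Z)-6-methyl-8-(phenylsulfonyl)(1,1-2H2)octa-2,6-diene-1,4-diol | [2H]C([2H])(O)/C=C/[C@H](O)C/C(C)=C\CS(=O)(=O)c1ccccc1 | intermediate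
11 | (2E,4R,6Z)-1,4-bis(tert-butyldimethylsilyloxy)-6-methyl-8-(phenylsulfonyl)(1,1-2H2)octa-2,6-diene | [2H]C([2H])(O[Si](C)(C)C(C)(C)C)/C=C/[C@H](O[Si](C)(C)C(C)(C)C)C/C(C)=C\CS(=O)(=O)c1ccccc1 | intermediate
12 | prenyl acetate, 3-methylbut-2-en-1-yl acetate | CC(C)=CCOC(C)=O | starting material
13 | (2E)-3-methyl-4-oxobut-2-en-1-yl acetate | CC(=O)OC/C=C(\C)C=O | intermediate
14 | (2E)-4-hydroxy-3-methylbut-2-en-1-yl acetate | CC(=O)OC/C=C(\C)CO | intermediate
15 | (2E)-4-bromo-3-methylbut-2-en-1-yl acetate | CC(=O)OC/C=C(\C)CBr | intermediate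
16 | (2E,6Z,9R,10E)-9,12-bis(tert-butyldimethylsilyloxy)-3,7-dimethyl-5-(phenylsulfonyl)(12,12-2H2)dodeca-2,6,10-trien-1-yl acetate, both C5 epimers | [2H]C([2H])(O[Si](C)(C)C(C)(C)C)/C=C/[C@H](O[Si](C)(C)C(C)(C)C)C/C(C)=C\C(C/C(C)=C/COC(C)=O)S(=O)(=O)c1ccccc1 | intermediate
17 | (2E,6Z,9R,10E)-9,12-bis(tert-butyldimethylsilyloxy)-3,7-dimethyl(12,12-2H2)dodeca-2,6,10-trien-1-ol | OC/C=C(\C)CC/C=C(/C)C[C@@H](O[Si](C)(C)C(C)(C)C)/C=C/C([2H])([2H])O[Si](C)(C)C(C)(C)C | intermediate
18 | (2E,6Z,9R,10E)-9,12-bis(tert-butyldimethylsilyloxy)-1-chloro-3,7-dimethyl(12,12-2H2)dodeca-2,6,10-triene | ClC/C=C(\C)CC/C=C(/C)C[C@@H](O[Si](C)(C)C(C)(C)C)/C=C/C([2H])([2H])O[Si](C)(C)C(C)(C)C | intermediate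
19 | (2E,4R,6Z,10E)-4-(tert-butyldimethylsilyloxy)-12-chloro-6,10-dimethyl(1,1-2H2)dodeca-2,6,10-trien-1-ol | ClC/C=C(\C)CC/C=C(/C)C[C@@H](O[Si](C)(C)C(C)(C)C)/C=C/C([2H])([2H])O | intermediate
20 | (3E,7Z,10R,11E)-10-(tert-butyldimethylsilyloxy)-4,8-dimethyl(13,13-2H2)-1-oxacyclotrideca-3,7,11-triene | O1C/C=C(\C)CC/C=C(/C)C[C@@H](O[Si](C)(C)C(C)(C)C)/C=C/C1([2H])[2H] | intermediate
21 | (1S,2E,6Z,9R,10R)-9-(tert-butyldimethylsilyloxy)-10-[(2,2-2H2)ethenyl]-3,7-dimethylcyclodeca-2,6-dien-1-ol | O[C@H]1/C=C(\C)CC/C=C(/C)C[C@@H](O[Si](C)(C)C(C)(C)C)[C@@H]1C=C([2H])[2H] | intermediate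
22 | (6S,7S,8R)-8-(tert-butyldimethylsilyloxy)-6-(triisopropylsilyloxy)(12,12-2H2)-13-norgermacra-1(10)Z,4E,11-triene | CC(C)[Si](C(C)C)(C(C)C)O[C@H]1/C=C(\C)CC/C=C(/C)C[C@@H](O[Si](C)(C)C(C)(C)C)[C@@H]1C=C([2H])[2H] | intermediate
23 | 9-[(6S,7S,8R)-8-(tert-butyldimethylsilyloxy)-6-(triisopropylsilyloxy)(12,12-2H2)-13-norgermacra-1(10)Z,4E-dien-12-yl]-9-borabicyclo[3.3.1]nonane | CC(C)[Si](C(C)C)(C(C)C)O[C@H]1/C=C(\C)CC/C=C(/C)C[C@@H](O[Si](C)(C)C(C)(C)C)[C@@H]1CC([2H])([2H])B1C2CCCC1CCC2 | intermediate
24 | (6S,7S,8R)-8-(tert-butyldimethylsilyloxy)-6-(triisopropylsilyloxy)(12,12-2H2)-13-norgermacra-1(10)Z,4E-dien-12-ol | CC(C)[Si](C(C)C)(C(C)C)O[C@H]1/C=C(\C)CC/C=C(/C)C[C@@H](O[Si](C)(C)C(C)(C)C)[C@@H]1CC([2H])([2H])O | intermediate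
25 | (6S,7S,8R)-6-(triisopropylsilyloxy)(12,12-2H2)-13-norgermacra-1(10)Z,4E-diene-8,12-diol | CC(C)[Si](C(C)C)(C(C)C)O[C@H]1/C=C(\C)CC/C=C(/C)C[C@@H](O)[C@@H]1CC([2H])([2H])O | intermediate
26 | (6S,7S,8R)-8,12-epoxy-6-(triisopropylsilyloxy)(12-2H)-13-norgermacra-1(10)Z,4E-dien-12-ol (lactol, both C12 epimers) | CC(C)[Si](C(C)C)(C(C)C)O[C@H]1/C=C(\C)CC/C=C(/C)C[C@H]2OC([2H])(O)C[C@H]12 | intermediate
27 | (6S,7S,8R)-6-(triisopropylsilyloxy)-13-norgermacra-1(10)Z,4E-dien-12,8-olide | CC(C)[Si](C(C)C)(C(C)C)O[C@H]1/C=C(\C)CC/C=C(/C)C[C@H]2OC(=O)C[C@H]12 | intermediate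
28 | (6S,7S,8R,11S)-11-hydroxy-6-(triisopropylsilyloxy)-13-norgermacra-1(10)Z,4E-dien-12,8-olide | CC(C)[Si](C(C)C)(C(C)C)O[C@H]1/C=C(\C)CC/C=C(/C)C[C@H]2OC(=O)[C@@H](O)[C@H]12 | intermediate
29 | (6S,7S,8R,11S)-11-(triethylsilyloxy)-6-(triisopropylsilyloxy)-13-norgermacra-1(10)Z,4E-dien-12,8-olide | CC(C)[Si](C(C)C)(C(C)C)O[C@H]1/C=C(\C)CC/C=C(/C)C[C@H]2OC(=O)[C@@H](O[Si](CC)(CC)CC)[C@H]12 | intermediate
30 | (6S,7S,8R,11R)-11-(triethylsilyloxy)-6-(triisopropylsilyloxy)germacra-1(10)Z,4E-dien-12,8-olide | CC(C)[Si](C(C)C)(C(C)C)O[C@H]1/C=C(\C)CC/C=C(/C)C[C@H]2OC(=O)[C@](C)(O[Si](CC)(CC)CC)[C@H]12 | intermediate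
31 | (6S,7R,8R,11R)-6,11-dihydroxygermacra-1(10)Z,4E-dien-12,8-olide | O[C@H]1/C=C(\C)CC/C=C(/C)C[C@H]2OC(=O)[C@](C)(O)[C@H]12 | intermediate
32 | angelic anhydride, (2Z)-2-methylbut-2-enoic anhydride | C/C=C(/C)C(=O)OC(=O)/C(C)=C\C | starting material
33 | CNP0391997.3, (6S,7S,8R,11R)-6,11-bis[(2Z)-2-methylbut-2-enoyloxy]germacra-1(10)Z,4E-dien-12,8-olide | C/C=C(/C)C(=O)O[C@H]1/C=C(\C)CC/C=C(/C)C[C@H]2OC(=O)[C@](C)(OC(=O)/C(C)=C\C)[C@H]12 | target

## Step count and least certain steps

Total: 23 steps. Longest linear sequence: 21 steps (steps 1–6 and 9–23); steps 7 and 8 make the second fragment.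

**Step 14 (key step).**
- Risk: deprotonation at the wrong allylic position. C12 is part of the less substituted allyl unit and is acidified by the C8 oxygen. Its anion would lose the C8 silanolate by 1,4-elimination or shift onto C4. The deuterium label and the low temperature should reduce this, but may not suppress it. Attack on the wrong face of C7 and a competing [1,2] shift are the lesser risks.
- Fallback: a carbonyl allylation that forms the same C6–C7 bond without an ether. It sets out from 17 and returns at 21.
  - MnO2 in CH2Cl2 would oxidise the allylic alcohol to (2E,6Z,9R,10E)-9,12-bis(tert-butyldimethylsilyloxy)-3,7-dimethyl(12,12-2H2)dodeca-2,6,10-trienal F1.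
  - Buffered HF·pyridine would free the primary hydroxyl to give (2E,6Z,9R,10E)-9-(tert-butyldimethylsilyloxy)-12-hydroxy-3,7-dimethyl(12,12-2H2)dodeca-2,6,10-trienal F2.
  - CBr4/PPh3 would give (2E,6Z,9R,10E)-12-bromo-9-(tert-butyldimethylsilyloxy)-3,7-dimethyl(12,12-2H2)dodeca-2,6,10-trienal F3.
  - CrCl2 in THF at high dilution (intramolecular Nozaki–Hiyama–Kishi allylation) would let the allylchromium attack the aldehyde through C7 in a six-membered chair. This gives the anti C6/C7 relation and the C7 vinyl group and should deliver 21.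

**Step 13 (macrocyclic etherification).**
- Risk: intermolecular etherification to oligomers, and loss of the allylic chloride by elimination or SN2′ attack, because closure of a 13-membered ring is slow.
- Fallback: the ether is given up altogether. The route is left at 17 and follows the chromium-mediated closure described for step 14 (through F1, F2 and F3) to 21. No further compound is needed.

**Step 21 (C11 methylation).**
- Risk: poor or reversed facial selectivity. The flexible ten-membered ring might expose the face of the enolate syn to C6.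
- Fallback: the order of the two enolate reactions is reversed, which helps if the face preference is opposite to the one assumed. It sets out from 27 and returns at 31.
  - LiN(i-Pr)2/MeI would give (6S,7S,8R)-6-(triisopropylsilyloxy)germacra-1(10)Z,4E-dien-12,8-olide F4 (both C11 epimers).
  - KN(SiMe3)2 and 2-(phenylsulfonyl)-3-phenyloxaziridine would then bring the oxygen in on the favoured face and give (6S,7S,8R,11R)-11-hydroxy-6-(triisopropylsilyloxy)germacra-1(10)Z,4E-dien-12,8-olide F5.
  - n-Bu4NF/AcOH would remove the silyl group and give 31.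

**Step 23 (double angeloylation).**
- Risk: incomplete acylation of the hindered tertiary alkoxide, and isomerisation of angelate to tiglate if the mixture has to be warmed.
- Fallback: the Z alkene is built after the ester bonds. It sets out from 31 and returns at 33.
  - 2-[Bis(2,2,2-trifluoroethoxy)phosphoryl]propanoic acid with DCC and DMAP (harmless here, since no angelate is present yet) would give (6S,7S,8R,11R)-6,11-bis{2-[bis(2,2,2-trifluoroethoxy)phosphoryl]propanoyloxy}germacra-1(10)Z,4E-dien-12,8-olide F6.
  - Still–Gennari olefination with KN(SiMe3)2, 18-crown-6 and acetaldehyde at −78 °C would form both (Z)-2-methylbut-2-enoates and give 33.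

## Further compounds

F1 | step 14 | (2E,6Z,9R,10E)-9,12-bis(tert-butyldimethylsilyloxy)-3,7-dimethyl(12,12-2H2)dodeca-2,6,10-trienal | O=C/C=C(\C)CC/C=C(/C)C[C@@H](O[Si](C)(C)C(C)(C)C)/C=C/C([2H])([2H])O[Si](C)(C)C(C)(C)C
F2 | step 14 | (2E,6Z,9R,10E)-9-(tert-butyldimethylsilyloxy)-12-hydroxy-3,7-dimethyl(12,12-2H2)dodeca-2,6,10-trienal | O=C/C=C(\C)CC/C=C(/C)C[C@@H](O[Si](C)(C)C(C)(C)C)/C=C/C([2H])([2H])O
F3 | step 14 | (2E,6Z,9R,10E)-12-bromo-9-(tert-butyldimethylsilyloxy)-3,7-dimethyl(12,12-2H2)dodeca-2,6,10-trienal | O=C/C=C(\C)CC/C=C(/C)C[C@@H](O[Si](C)(C)C(C)(C)C)/C=C/C([2H])([2H])Br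
F0 | step 13 | none | none
F4 | step 21 | (6S,7S,8R)-6-(triisopropylsilyloxy)germacra-1(10)Z,4E-dien-12,8-olide, both C11 epimers | CC(C)[Si](C(C)C)(C(C)C)O[C@H]1/C=C(\C)CC/C=C(/C)C[C@H]2OC(=O)C(C)[C@H]12
F5 | step 21 | (6S,7S,8R,11R)-11-hydroxy-6-(triisopropylsilyloxy)germacra-1(10)Z,4E-dien-12,8-olide | CC(C)[Si](C(C)C)(C(C)C)O[C@H]1/C=C(\C)CC/C=C(/C)C[C@H]2OC(=O)[C@](C)(O)[C@H]12
F6 | step 23 | (6S,7S,8R,11R)-6,11-bis{2-[bis(2,2,2-trifluoroethoxy)phosphoryl]propanoyloxy}germacra-1(10)Z,4E-dien-12,8-olide, mixture at the two phosphonate α-carbons | CC(C(=O)O[C@H]1/C=C(\C)CC/C=C(/C)C[C@H]2OC(=O)[C@](C)(OC(=O)C(C)P(=O)(OCC(F)(F)F)OCC(F)(F)F)[C@H]12)P(=O)(OCC(F)(F)F)OCC(F)(F)F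
A1 | alternative 1 | (S)-O-triethylsilyl lactate ester of the C8 alcohol with the adjacent cis-6,7-epoxide | CC(C)(C)[Si](C)(C)OC/C=C(/C)C[C@@H](OC(=O)[C@H](C)O[Si](CC)(CC)CC)[C@H]1O[C@H]1COCc1ccc(OC)cc1
A2 | alternative 1 | trans-γ-lactone with quaternary C11 and free C6 hydroxyl | CC(C)(C)[Si](C)(C)OC/C=C(/C)C[C@H]1OC(=O)[C@](C)(O[Si](CC)(CC)CC)[C@@H]1[C@@H](O)COCc2ccc(OC)cc2
A3 | alternative 2 | seco lactone with the Z diene and the E C4 alkenyl iodide | C=C/C=C(/C)C[C@H]1OC(=O)[C@](C)(O[Si](C)(C)C(C)(C)C)[C@@H]1[C@@H](O[Si](C)(C)C(C)(C)C)/C=C(\C)I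
A4 | alternative 2 | 6,11-bis(tert-butyldimethylsilyloxy)germacra-1(10)Z,4E-dien-12,8-olide | CC(C)(C)[Si](C)(C)O[C@H]1/C=C(\C)CC/C=C(/C)C[C@H]2OC(=O)[C@](C)(O[Si](C)(C)C(C)(C)C)[C@H]12
A5 | alternative 3 | C8 aldehyde tethered to the α-substituted allyl pinacolboronate (boron-bearing C1 not specified) | CC(C)(C)[Si](C)(C)O[C@@H](/C=C(\C)CCC(B1OC(C)(C)C(C)(C)O1)C(C)=C)[C@H](C=O)CC(=O)OC(C)(C)C
A6 | alternative 3 | (1(10)Z,4E)-cyclodecadien-8-ol with C6 silyl ether and C7 tert-butyl acetate branch | CC(C)(C)[Si](C)(C)O[C@H]1/C=C(\C)CC/C=C(/C)C[C@@H](O)[C@@H]1CC(=O)OC(C)(C)C
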